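Plan
1. Numbering: ring A = C-1, C-2, C-3 (C=O), C-4 (CMe2), C-5, C-10; ring B = C-5 to C-10 (C-8 carbinol, C-9 carries the chain); chain C-11 to C-23 counted outward from C-9 (C-23 = CH2OAc); β = face of the C-10 methyl.
2. Cuts: acetate C–O; C-18–C-19 and C-18–CH3, both traced to the two C–Cl bonds of a C-17H=C-18Cl2 terminus; C-15–C-16 with the C-13=C-14 olefin (Claisen) and C-13–C-14 (Grignard); ring A at C-1–C-10 and C-4=C-5, plus both C-4 methyls; C-8–CH3, C-9–C-11 and C-10–CH3 back to p-benzoquinone mono(dimethyl ketal); the C-19–C-23 piece comes from acrolein.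
3. Forward order: ring B first (steps 1–4); then ring A by annulation, the cis ring fusion and the gem-dimethyl group (steps 5–7); growth of the chain to C-17 (steps 8–12); union with the C-19–C-23 piece at C-18 (step 16); methylation of C-18, desilylation and acetylation.
4. Enabling feature: C-18 is the vinylic carbon of the central olefin that carries two carbon groups (CH3 and C-19), opposite C-17, which carries H and C-16. As C-17H=C-18Cl2 its two C–Cl bonds differ only in lying cis or trans to C-16, so one cross-coupling joins the fragments and fixes the E geometry at once; the second chloride is then exchanged for methyl with retention.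
5. Stereocentres: C-9 (and, for the time being, C-10) from a catalytic asymmetric conjugate addition followed by anti allylation; C-8 from axial 1,2-addition of methyl cis to the C-9 substituent; quaternary C-10 from a Michael addition anti to the C-9 chain; C-5 from hydrogenation on the face of the C-10 methyl.
6. Olefins: C-13=C-14 from a chair Claisen rearrangement; C-17=C-18 from the site-selective coupling and a stereoretentive methylation; C-21=C-22 from a stabilised Wittig reaction.

Key step: step 16

Remark: as written, the SMILES places H-5 on the same face as the C-10 methyl (5S,8R,9R,10S; a cis-fused decalin, unlike the trans-fused bicycle of sclareolide), so a de novo route to exactly this configuration is planned.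

Step 1
Reactants: 1 4,4-dimethoxycyclohexa-2,5-dien-1-one
Product: 3 (5R,6R)-6-allyl-4,4-dimethoxy-5-methylcyclohex-2-en-1-one (allyl trans to methyl), via methylzinc dienolate 2 (not isolated)
Conditions: Me2Zn, Cu(OTf)2 (2 mol %), chiral O,O'-(1,1'-binaphthalene-2,2'-diyl) N,N-bis(1-phenylethyl)phosphoramidite (4 mol %, enantiomer that gives 5R), toluene, −25 °C; then allyl acetate, Pd(PPh3)4 (2 mol %), 0 °C
Reagents that add atoms: dimethylzinc (C[Zn]C); allyl acetate (C=CCOC(C)=O)
Why: Copper-catalysed asymmetric conjugate addition of Me2Zn desymmetrises the achiral dienone (the phosphoramidite complex selects one enantiotopic enone face and so fixes the methyl-bearing carbon, the later C-10), and the zinc enolate is then allylated under Pd(PPh3)4 catalysis (Tsuji–Trost allylation) anti to that methyl group, which sets C-9.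

Step 2
Reactants: 3 (5R,6R)-6-allyl-4,4-dimethoxy-5-methylcyclohex-2-en-1-one
Product: 4 (1R,5R,6R)-6-allyl-4,4-dimethoxy-1,5-dimethylcyclohex-2-en-1-ol (1-methyl cis to allyl; hydroxyl trans to allyl)
Conditions: MeLi, THF, −78 °C
Reagents that add atoms: methyllithium ([Li]C)
Why: 1,2-Addition of an organolithium to an enone; attack along the axial trajectory of the half-chair, on the face away from the 1,3-related methyl group, should place the new methyl cis to the allyl group and the hydroxyl trans to it, which sets C-8.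

Step 3
Reactants: 4 (1R,5R,6R)-6-allyl-4,4-dimethoxy-1,5-dimethylcyclohex-2-en-1-ol
Product: 7 (4R,5R,6R)-4-hydroxy-5-(3-hydroxypropyl)-4,6-dimethylcyclohex-2-en-1-one, via 9-BBN adduct 5 (not isolated), via ketal diol 6 (not isolated)
Conditions: 9-BBN, THF, 0 °C to rt; NaOH, H2O2, 0 °C; then aq. oxalic acid, THF, rt
Reagents that add atoms: 9-borabicyclo[3.3.1]nonane (B1C2CCCC1CCC2; boron only in 5); hydrogen peroxide (OO); water (O)
Why: Anti-Markovnikov hydroboration–oxidation with 9-BBN acts only on the terminal allyl olefin (the ring olefin lies between two fully substituted carbons), and the acid work-up hydrolyses the allylic dimethyl ketal to the enone without touching a stereocentre.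

Step 4
Reactants: 7 (4R,5R,6R)-4-hydroxy-5-(3-hydroxypropyl)-4,6-dimethylcyclohex-2-en-1-one
Product: 8 (4R,5R,6R)-4-(TBS-oxy)-5-[3-(TBS-oxy)propyl]-4,6-dimethylcyclohex-2-en-1-one (TBS = tert-butyldimethylsilyl)
Conditions: TBSOTf, 2,6-lutidine, CH2Cl2, −78 to 0 °C
Reagents that add atoms: tert-butyldimethylsilyl triflate (CC(C)(C)[Si](C)(C)OS(=O)(=O)C(F)(F)F)
Why: Silylation with the silyl triflate caps the primary and the hindered tertiary hydroxyl, which would otherwise be methylated in step 7 or interfere with the enolate chemistry of step 5.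

Step 5
Reactants: 8 bis-TBS enone
Product: 10 8α-(TBS-oxy)-9β-[3-(TBS-oxy)propyl]-8β,10β-dimethyl-Δ4,6-decalin-3-one, via silyl diketone 9 (not isolated)
Conditions: LiN(i-Pr)2, THF, −78 °C; 3-(trimethylsilyl)but-3-en-2-one, −78 to −20 °C; then KOH, MeOH, rt to 50 °C
Reagents that add atoms: 3-(trimethylsilyl)but-3-en-2-one (CC(=O)C(=C)[Si](C)(C)C)
Why: Robinson annulation with an α-silyl vinyl ketone as Michael acceptor: the methyl-bearing carbon (C-10) is the only enolisable position of the enone, its lithium enolate should add anti to the C-9 chain (and away from the axial C-8 methyl), which sets the quaternary C-10 with its methyl cis to the chain, and methanolic KOH then removes silicon and closes ring A by aldol condensation.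

Step 6
Reactants: 10 Δ4,6-dien-3-one
Product: 11 5β-H (cis-fused) 8α-(TBS-oxy)-9β-[3-(TBS-oxy)propyl]-8β,10β-dimethyldecalin-3-one
Conditions: H2 (1 atm), Pd/C, pyridine, rt
Reagents that add atoms: none
Why: Heterogeneous hydrogenation saturates both olefins of the 4,6-dien-3-one; on palladium in pyridine hydrogen should be delivered to C-5 on the face of the angular methyl, as it is with 10-methyl-4-en-3-ones of the steroid series, which sets the cis ring fusion, and pyridine holds back hydrogenolysis of the allylic silyl ether.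

Step 7
Reactants: 11 cis-fused 3-ketone
Product: 12 cis-fused 8α-(TBS-oxy)-9β-[3-(TBS-oxy)propyl]-4,4,8β,10β-tetramethyldecalin-3-one
Conditions: KOt-Bu, MeI, t-BuOH–THF, 0 °C to rt
Reagents that add atoms: iodomethane (CI)
Why: Exhaustive enolate alkylation under equilibrating conditions; a cis-fused 3-ketone enolises towards C-4 (as 5β-3-keto steroids do), so both methyl groups should enter at C-4 and no stereocentre is formed.

Step 8
Reactants: 12 bis-TBS ketone
Product: 13 cis-fused 8α-(TBS-oxy)-9β-(3-hydroxypropyl)-4,4,8β,10β-tetramethyldecalin-3-one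
Conditions: PPTS, MeOH, rt
Reagents that add atoms: none
Why: Acid-catalysed methanolysis removes the unhindered primary TBS ether much faster than the tertiary one at C-8.

Step 9
Reactants: 13 primary alcohol
Product: 14 C-13 aldehyde (as 13 with the C-9 chain CH2CH2CHO)
Conditions: Dess–Martin periodinane, NaHCO3, CH2Cl2, 0 °C to rt
Reagents that add atoms: none
Why: Dess–Martin oxidation of the primary alcohol to the aldehyde under buffered conditions that leave the ketone and the silyl ether alone.

Step 10
Reactants: 14 C-13 aldehyde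
Product: 15 allylic alcohol (C-9 chain CH2CH2CH(OH)C(CH3)=CH2; both C-13 epimers)
Conditions: CH2=C(CH3)MgBr, THF, −78 °C
Reagents that add atoms: isopropenylmagnesium bromide (CC(=C)[Mg]Br)
Why: Grignard addition, chemoselective for the aldehyde over the ketone flanked by the quaternary C-4; the new carbinol centre at C-13 forms as a mixture that is of no consequence because it is destroyed in step 11.

Step 11
Reactants: 15 allylic alcohol
Product: 17 (E)-C-17 aldehyde (C-9 chain CH2CH2CH=C(CH3)CH2CH2CHO), via allyl vinyl ether 16 (not isolated)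
Conditions: n-butyl vinyl ether, Pd(OCOCF3)2 (5 mol %), 4,7-diphenyl-1,10-phenanthroline, Et3N, 75 °C; then xylene, 140 °C
Reagents that add atoms: butyl vinyl ether (C=COCCCC)
Why: Palladium-catalysed transfer vinylation gives the allyl vinyl ether, and the Claisen rearrangement through a chair transition state with the C-12 chain equatorial forms C-15–C-16 and should give the E-configured C-13=C-14 olefin.

Step 12
Reactants: 17 (E)-C-17 aldehyde
Product: 18 1,1-dichloroalkene (C-9 chain CH2CH2CH=C(CH3)CH2CH2CH=CCl2)
Conditions: PPh3, CBrCl3, MeCN, 0 °C to rt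
Reagents that add atoms: bromotrichloromethane (ClC(Cl)(Cl)Br)
Why: Wittig-type dichloromethylenation with the ylide generated from PPh3 and CBrCl3 converts the aldehyde into the 1,1-dichloroalkene, while the hindered ketone does not react.

Step 13
Reactants: 19 acrolein; 20 ethyl 2-(triphenylphosphoranylidene)propanoate
Product: 21 ethyl (E)-2-methylpenta-2,4-dienoate
Conditions: CH2Cl2, 0 °C to rt
Reagents that add atoms: none
Why: Wittig reaction of a stabilised ylide with an unhindered aldehyde, which should give the E-configured trisubstituted olefin (the later C-21=C-22).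

Step 14
Reactants: 21 ethyl (E)-2-methylpenta-2,4-dienoate
Product: 22 (E)-2-methylpenta-2,4-dien-1-ol
Conditions: i-Bu2AlH, CH2Cl2, −78 °C
Reagents that add atoms: none
Why: 1,2-Reduction of the dienoate to the allylic alcohol with i-Bu2AlH, which leaves the diene untouched.

Step 15
Reactants: 22 (E)-2-methylpenta-2,4-dien-1-ol
Product: 23 tert-butyldimethyl{[(E)-2-methylpenta-2,4-dien-1-yl]oxy}silane
Conditions: TBSCl, imidazole, CH2Cl2, 0 °C to rt
Reagents that add atoms: tert-butyldimethylsilyl chloride (CC(C)(C)[Si](C)(C)Cl)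
Why: Standard silylation of the primary allylic alcohol, so that no allylic ester is exposed to the palladium catalysts of steps 16 and 17.

Step 16
Reactants: 23 silyl dienyl ether; 18 1,1-dichloroalkene
Product: 25 (Z)-18-chloro triene (chain as in the target with Cl in place of the C-18 methyl, C-19 trans to C-16; C-23 and C-8 as TBS ethers), via alkylborane 24 (not isolated)
Conditions: 23, 9-BBN, THF, 0 °C to rt; then 18, Pd2(dba)3 (2.5 mol %), Xantphos (5 mol %), K3PO4 (3 M aq.), THF, 65 °C
Reagents that add atoms: 9-borabicyclo[3.3.1]nonane (B1C2CCCC1CCC2; its boron bicycle is present only in 24)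
Why: B-alkyl Suzuki–Miyaura coupling of a 1,1-dichloro-1-alkene: zerovalent palladium bearing the wide-bite-angle bisphosphine inserts into the C-18–Cl bond that lies trans to C-16, the hydroxyborate formed from 24 transfers its primary alkyl group (C-19) to palladium, and reductive elimination forms C-18–C-19 with retention at the olefin. The closest known reaction type is the trans-selective monoalkylation of 1,1-dichloro- and 1,1-dibromo-1-alkenes with 9-alkyl-9-BBN or alkylzinc reagents, which gives (Z)-2-halo-2-alkenes. No ring is closed and no stereocentre is formed; the new stereo-element is the geometry of the C-17=C-18 olefin, controlled by the steric difference between the two geminal C–Cl bonds and completed in step 17 when the remaining chloride is replaced by methyl with retention. The step needs site selectivity (trans over cis chloride) and mono- over double coupling, both secured by the C-16 methylene group, which shields the cis chloride and makes the product, a more hindered and more electron-rich trisubstituted alkenyl chloride, unreactive under these conditions. It also needs chemoselectivity, secured because 9-BBN hydroborates diene 23 only at its terminal vinyl group and because the hindered C-3 ketone and the silyl ethers of 18 are inert to the borate and to aqueous phosphate.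

Step 17
Reactants: 25 (Z)-18-chloro triene
Product: 26 all-E triene bis-TBS ether (target skeleton with C-23 OTBS and C-8 OTBS)
Conditions: Me2Zn, Pd(P(t-Bu)3)2 (5 mol %), THF, 50 °C
Reagents that add atoms: dimethylzinc (C[Zn]C)
Why: Negishi coupling of the alkenyl chloride with Me2Zn; with the electron-rich Pd(P(t-Bu)3)2 catalyst oxidative addition and reductive elimination proceed with retention, so the methyl group ends cis to C-16 and the C-17=C-18 olefin is E.

Step 18
Reactants: 26 bis-TBS ether
Product: 27 diol (C-23 primary allylic alcohol and C-8 tertiary alcohol; otherwise the target skeleton)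
Conditions: Bu4NF, THF, 50 °C
Reagents that add atoms: none
Why: Fluoride-mediated desilylation removes both the primary allylic and the tertiary silyl ether, while the ketone and the olefins are inert.

Step 19
Reactants: 27 diol
Product: 28 target as drawn in the SMILES
Conditions: Ac2O, pyridine, CH2Cl2, 0 °C
Reagents that add atoms: acetic anhydride (CC(=O)OC(C)=O)
Why: Acylation of the primary allylic alcohol; the tertiary C-8 hydroxyl is too hindered to react under these mild conditions, so the monoacetate should result.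

Compound list
1 | 4,4-dimethoxycyclohexa-2,5-dien-1-one | COC1(OC)C=CC(=O)C=C1 | starting material
2 | methylzinc dienolate of (5R)-4,4-dimethoxy-5-methylcyclohex-2-en-1-one | C[Zn]OC1=C[C@@H](C)C(OC)(OC)C=C1 | intermediate
3 | (5R,6R)-6-allyl-4,4-dimethoxy-5-methylcyclohex-2-en-1-one | C=CC[C@@H]1[C@@H](C)C(OC)(OC)C=CC1=O | intermediate
4 | (1R,5R,6R)-6-allyl-4,4-dimethoxy-1,5-dimethylcyclohex-2-en-1-ol | C=CC[C@@H]1[C@@H](C)C(OC)(OC)C=C[C@@]1(C)O | intermediate
5 | 9-BBN adduct of 4 (boron on the terminal carbon of the former allyl group) | B1(CCC[C@@H]3[C@@H](C)C(OC)(OC)C=C[C@@]3(C)O)C2CCCC1CCC2 | intermediate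
6 | (1R,5R,6R)-6-(3-hydroxypropyl)-4,4-dimethoxy-1,5-dimethylcyclohex-2-en-1-ol | OCCC[C@@H]1[C@@H](C)C(OC)(OC)C=C[C@@]1(C)O | intermediate
7 | (4R,5R,6R)-4-hydroxy-5-(3-hydroxypropyl)-4,6-dimethylcyclohex-2-en-1-one | OCCC[C@@H]1[C@@H](C)C(=O)C=C[C@@]1(C)O | intermediate
8 | (4R,5R,6R)-4-(TBS-oxy)-5-[3-(TBS-oxy)propyl]-4,6-dimethylcyclohex-2-en-1-one | CC(C)(C)[Si](C)(C)OCCC[C@@H]1[C@@H](C)C(=O)C=C[C@@]1(C)O[Si](C)(C)C(C)(C)C | intermediate
9 | silyl diketone: 8 with a 3-oxo-2-(trimethylsilyl)butyl group on the methyl-bearing α-carbon, trans to the silyloxypropyl chain (mixture at the silyl-bearing carbon) | CC(C)(C)[Si](C)(C)OCCC[C@@H]1[C@@](C)(CC(C(C)=O)[Si](C)(C)C)C(=O)C=C[C@@]1(C)O[Si](C)(C)C(C)(C)C | intermediate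
10 | 8α-(TBS-oxy)-9β-[3-(TBS-oxy)propyl]-8β,10β-dimethyl-Δ4,6-decalin-3-one | CC(C)(C)[Si](C)(C)OCCC[C@@H]1[C@@]2(C)CCC(=O)C=C2C=C[C@@]1(C)O[Si](C)(C)C(C)(C)C | intermediate
11 | 5β-H (cis-fused) 8α-(TBS-oxy)-9β-[3-(TBS-oxy)propyl]-8β,10β-dimethyldecalin-3-one | CC(C)(C)[Si](C)(C)OCCC[C@@H]1[C@@]2(C)CCC(=O)C[C@H]2CC[C@@]1(C)O[Si](C)(C)C(C)(C)C | intermediate
12 | cis-fused 8α-(TBS-oxy)-9β-[3-(TBS-oxy)propyl]-4,4,8β,10β-tetramethyldecalin-3-one | CC(C)(C)[Si](C)(C)OCCC[C@@H]1[C@@]2(C)CCC(=O)C(C)(C)[C@H]2CC[C@@]1(C)O[Si](C)(C)C(C)(C)C | intermediate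
13 | cis-fused 8α-(TBS-oxy)-9β-(3-hydroxypropyl)-4,4,8β,10β-tetramethyldecalin-3-one | OCCC[C@@H]1[C@@]2(C)CCC(=O)C(C)(C)[C@H]2CC[C@@]1(C)O[Si](C)(C)C(C)(C)C | intermediate
14 | C-13 aldehyde: 3-(decalin-9β-yl)propanal, decalin unit as in 13 | O=CCC[C@@H]1[C@@]2(C)CCC(=O)C(C)(C)[C@H]2CC[C@@]1(C)O[Si](C)(C)C(C)(C)C | intermediate
15 | allylic alcohol: 2-methyl-5-(decalin-9β-yl)pent-1-en-3-ol, both C-13 epimers, decalin unit as in 13 | C=C(C)C(O)CC[C@@H]1[C@@]2(C)CCC(=O)C(C)(C)[C@H]2CC[C@@]1(C)O[Si](C)(C)C(C)(C)C | intermediate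
16 | vinyl ether of 15 | C=COC(CC[C@@H]1[C@@]2(C)CCC(=O)C(C)(C)[C@H]2CC[C@@]1(C)O[Si](C)(C)C(C)(C)C)C(C)=C | intermediate
17 | (E)-4-methyl-7-(decalin-9β-yl)hept-4-enal, decalin unit as in 13 | O=CCC/C(C)=C/CC[C@@H]1[C@@]2(C)CCC(=O)C(C)(C)[C@H]2CC[C@@]1(C)O[Si](C)(C)C(C)(C)C | intermediate
18 | (5E)-1,1-dichloro-5-methyl-8-(decalin-9β-yl)octa-1,5-diene, decalin unit as in 13 | ClC(Cl)=CCC/C(C)=C/CC[C@@H]1[C@@]2(C)CCC(=O)C(C)(C)[C@H]2CC[C@@]1(C)O[Si](C)(C)C(C)(C)C | intermediate
19 | acrolein | C=CC=O | starting material
20 | ethyl 2-(triphenylphosphoranylidene)propanoate | CCOC(=O)C(C)=P(c1ccccc1)(c1ccccc1)c1ccccc1 | starting material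
21 | ethyl (E)-2-methylpenta-2,4-dienoate | CCOC(=O)/C(C)=C/C=C | intermediate
22 | (E)-2-methylpenta-2,4-dien-1-ol | OC/C(C)=C/C=C | intermediate
23 | tert-butyldimethyl{[(E)-2-methylpenta-2,4-dien-1-yl]oxy}silane | CC(C)(C)[Si](C)(C)OC/C(C)=C/C=C | intermediate
24 | 9-[(E)-5-(TBS-oxy)-4-methylpent-3-en-1-yl]-9-borabicyclo[3.3.1]nonane | CC(C)(C)[Si](C)(C)OC/C(C)=C/CCB1C2CCCC1CCC2 | intermediate
25 | (Z)-18-chloro triene: target skeleton with Cl in place of the C-18 methyl (C-19 trans to C-16), C-23 OTBS, C-8 OTBS | CC(C)(C)[Si](C)(C)OC/C(C)=C/CC/C(Cl)=C/CC/C(C)=C/CC[C@@H]1[C@@]2(C)CCC(=O)C(C)(C)[C@H]2CC[C@@]1(C)O[Si](C)(C)C(C)(C)C | intermediate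
26 | all-E triene with C-23 OTBS and C-8 OTBS | CC(C)(C)[Si](C)(C)OC/C(C)=C/CC/C(C)=C/CC/C(C)=C/CC[C@@H]1[C@@]2(C)CCC(=O)C(C)(C)[C@H]2CC[C@@]1(C)O[Si](C)(C)C(C)(C)C | intermediate
27 | diol: the C-23 alcohol corresponding to the target (8α-OH free) | OC/C(C)=C/CC/C(C)=C/CC/C(C)=C/CC[C@@H]1[C@@]2(C)CCC(=O)C(C)(C)[C@H]2CC[C@@]1(C)O | intermediate
28 | target as drawn (5S,8R,9R,10S) | CC(=O)OC/C(C)=C/CC/C(C)=C/CC/C(C)=C/CC[C@@H]1[C@@]2(C)CCC(=O)C(C)(C)[C@H]2CC[C@@]1(C)O | target

Total steps: 19. Longest linear sequence: 16 steps (steps 1–12, then 16–19).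

Steps most likely to fail

Step 7. The process at risk is loss of regiocontrol in the enolisation of the cis-fused ketone, so that methylation takes place at C-2 in competition with C-4, together with over-methylation. The fallback builds the first C-4 methyl in during the annulation. It sets out from 8: the lithium enolate is added to 2-(trimethylsilyl)pent-1-en-3-one to give the silyl diketone F1, which KOH in MeOH converts into the 4-methyl-Δ4,6-dien-3-one F2. Hydrogenation (H2, Pd/C, pyridine, raised pressure) gives the cis-fused 4-methyl ketone F3 (mixture at C-4). Under equilibration with KOt-Bu this ketone forms the more substituted enolate, towards C-4, and a single methylation with MeI brings the route back to 12.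

Step 6. The process at risk is poor facial selectivity of hydrogen delivery at C-5 (giving the trans-fused isomer), and hydrogenolysis of the allylic C-8–O bond. The fallback uses hydroxyl-directed homogeneous hydrogenation. It sets out from 10: Luche reduction (NaBH4, CeCl3·7H2O, MeOH), with hydride entering from the α face, gives the 3β-allylic alcohol F4. Hydrogenation with [Ir(cod)(PCy3)(py)]PF6 in CH2Cl2 is directed by the 3β-hydroxyl to the β face of C-4=C-5 and gives the cis-fused alcohol F5. Dess–Martin oxidation brings the route back to 11.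

Step 2. The process at risk is poor or reversed facial selectivity of the methyl addition, which would give the C-8 epimer. The fallback introduces carbon and oxygen at C-8 in the opposite order. It sets out from 3: Wittig methylenation (Ph3P=CH2, THF) gives the exocyclic diene F6. Epoxidation of the exocyclic olefin (mCPBA, NaHCO3, CH2Cl2), on the face that the nucleophile preferred, places oxygen there and gives the spiro-epoxide F7. Hydride opening at the primary carbon (LiBHEt3, THF) brings the route back to 4.

Further compounds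
F1 | step 7 | silyl diketone: 8 with a 3-oxo-2-(trimethylsilyl)pentyl group on the methyl-bearing α-carbon, trans to the silyloxypropyl chain | CC(C)(C)[Si](C)(C)OCCC[C@@H]1[C@@](C)(CC(C(=O)CC)[Si](C)(C)C)C(=O)C=C[C@@]1(C)O[Si](C)(C)C(C)(C)C
F2 | step 7 | 8α-(TBS-oxy)-9β-[3-(TBS-oxy)propyl]-4,8β,10β-trimethyl-Δ4,6-decalin-3-one | CC(C)(C)[Si](C)(C)OCCC[C@@H]1[C@@]2(C)CCC(=O)C(C)=C2C=C[C@@]1(C)O[Si](C)(C)C(C)(C)C
F3 | step 7 | cis-fused 8α-(TBS-oxy)-9β-[3-(TBS-oxy)propyl]-4,8β,10β-trimethyldecalin-3-one (mixture at C-4) | CC(C)(C)[Si](C)(C)OCCC[C@@H]1[C@@]2(C)CCC(=O)C(C)[C@H]2CC[C@@]1(C)O[Si](C)(C)C(C)(C)C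
F4 | step 6 | 3β-hydroxy-8α-(TBS-oxy)-9β-[3-(TBS-oxy)propyl]-8β,10β-dimethyl-Δ4,6-decalin | CC(C)(C)[Si](C)(C)OCCC[C@@H]1[C@@]2(C)CC[C@H](O)C=C2C=C[C@@]1(C)O[Si](C)(C)C(C)(C)C
F5 | step 6 | cis-fused 3β-hydroxy-8α-(TBS-oxy)-9β-[3-(TBS-oxy)propyl]-8β,10β-dimethyldecalin | CC(C)(C)[Si](C)(C)OCCC[C@@H]1[C@@]2(C)CC[C@H](O)C[C@H]2CC[C@@]1(C)O[Si](C)(C)C(C)(C)C
F6 | step 2 | (5R,6R)-6-allyl-4,4-dimethoxy-5-methyl-1-methylidenecyclohex-2-ene | C=CC[C@@H]1[C@@H](C)C(OC)(OC)C=CC1=C
F7 | step 2 | spiro-epoxide of F6 at the exocyclic olefin (oxygen trans to the allyl group) | C=CC[C@@H]1[C@@H](C)C(OC)(OC)C=C[C@]12CO2
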